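**Retrosynthetic overview**
- The last bond made is C2–C1', between ring C and ring B. This splits the (2S)-flavanone into 7-hydroxy-8-prenylchromone and 6-bromo-2,2-dimethyl-8-prenyl-2H-chromene.
- Chromone C2 is normally an acceptor carbon. It is turned into a nickel-bound homoenolate carbon (a 1-silyloxyallylnickel) and joined to the C–Br carbon, a second electrophile. The chiral ligand sets C2 in the same event.
- Chromone fragment: rings A and C are bought as 7-hydroxychromone. The 8-prenyl group comes from O-(1,1-dimethylallyl)ation followed by aromatic Claisen rearrangement.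
- Bromide fragment: ring B is bought as 4-bromophenol. It is C-prenylated at the ortho position, then the pyran ring is closed with prenal by oxa-6π electrocyclisation.
- Ring order: the dimethylpyran ring is the only ring built (step 4). No ring is formed after the coupling.

Assumption: the SMILES descriptor is read as (2S). The ligand enantiomer that gives (2S) cannot be predicted safely, so it is chosen by a test run (circular dichroism, chiral HPLC).

**Step 1**
Reactants: 1 7-hydroxy-4H-chromen-4-one; 2 tert-butyl 2-methylbut-3-en-2-yl carbonate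
Product: 3 7-[(2-methylbut-3-en-2-yl)oxy]-4H-chromen-4-one
Conditions: Pd(PPh3)4 (3 mol%), THF, 0 °C to rt
Reagents that add atoms: none
Why: Tsuji–Trost O-allylation, in which decarboxylative ionisation of 2 gives a 1,1-dimethylallyl-palladium species and tert-butoxide, the acidic phenol is deprotonated, and the phenoxide attacks the more substituted allyl terminus under kinetic control at low temperature.

**Step 2**
Reactants: 3 7-[(2-methylbut-3-en-2-yl)oxy]-4H-chromen-4-one
Product: 5 7-hydroxy-8-(3-methylbut-2-en-1-yl)-4H-chromen-4-one, via ortho-dienone 4 (not isolated)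
Conditions: PhNEt2, 130 °C
Reagents that add atoms: none
Why: Aromatic Claisen rearrangement, in which the [3,3] shift inverts the tertiary allyl unit to a linear prenyl group and goes to C8 because the C7–C8 bond of 7-oxychromones has the higher double-bond character, while the basic solvent suppresses acid-induced loss of isoprene.

**Step 3**
Reactants: 6 4-bromophenol; 7 1-bromo-3-methylbut-2-ene (prenyl bromide)
Product: 8 4-bromo-2-(3-methylbut-2-en-1-yl)phenol
Conditions: NaH, toluene, 0 °C to 40 °C
Reagents that add atoms: none
Why: Ortho C-alkylation of a phenol salt in a non-polar medium, where the tight O–Na ion pair shields oxygen so the ortho carbon attacks prenyl bromide in SN2 fashion, and the para position is blocked by bromine.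

**Step 4**
Reactants: 8 4-bromo-2-(3-methylbut-2-en-1-yl)phenol; 9 3-methylbut-2-enal (prenal)
Product: 12 6-bromo-2,2-dimethyl-8-(3-methylbut-2-en-1-yl)-2H-chromene, via benzodioxaborinine 10 (not isolated), via ortho-quinone methide 11 (not isolated)
Conditions: PhB(OH)2 (1.2 equiv), EtCO2H (0.3 equiv), toluene, reflux, Dean–Stark
Reagents that add atoms: none
Why: Boronic acid-templated ortho-hydroxyalkylation at the only free ortho position gives 10, which loses the boron unit on heating to give 11, and 11 closes by oxa-6π electrocyclisation to the 2,2-dimethylchromene.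

**Step 5**
Reactants: 5 7-hydroxy-8-(3-methylbut-2-en-1-yl)-4H-chromen-4-one; 12 6-bromo-2,2-dimethyl-8-(3-methylbut-2-en-1-yl)-2H-chromene
Product: 16 (2S)-2-[2,2-dimethyl-8-(3-methylbut-2-en-1-yl)-2H-chromen-6-yl]-7-hydroxy-8-(3-methylbut-2-en-1-yl)-2,3-dihydro-4H-chromen-4-one, via chromone triethylsilyl ether 13 (not isolated), via silyloxyallylnickel homoenolate 14 (not isolated), via bis-silyl flav-3-ene 15 (not isolated)
Conditions: 5, NaH (1.05 equiv), Et3SiCl (3 equiv), THF–DMA, 0 °C; then 12 (1.2 equiv), NiBr2(dme) (10 mol%), t-BuPyOx (12 mol%, enantiomer giving the 2S flavanone), Mn powder (3 equiv), 25 °C; then 1 M HCl, 0 °C to rt, same flask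
Reagents that add atoms: none
Why: Proposed new method: ligated zerovalent nickel and Et3SiCl convert chromone 13, whose C2 is normally an acceptor carbon, into the η3-(1-silyloxyallyl)nickel 14, a homoenolate equivalent with a metal-bound nucleophilic C2, which after one-electron reduction by Mn takes up aryl bromide 12 (a second electrophile) and forms the C2–C1' bond by reductive elimination from trivalent nickel on the face left open by the tert-butyl oxazoline, so that (S)-C2 is set in the bond-forming event and the acid quench frees ketone and phenol from 15 by C3 protonation without a free enolate (no retro-oxa-Michael racemisation); the closest known reaction types are the nickel-catalysed reductive conjugate arylation of enones with aryl halides, chlorosilane and Mn (cross-electrophile coupling, enantioselective on carbocyclic enones) and the nickel-catalysed arylation of 2-alkoxy-2H-chromenes through chromenyl-nickel species.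

**Compound list**
1 | 7-hydroxy-4H-chromen-4-one (7-hydroxychromone) | O=c1ccoc2cc(O)ccc12 | starting material
2 | tert-butyl 2-methylbut-3-en-2-yl carbonate (catalogue reagent) | C=CC(C)(C)OC(=O)OC(C)(C)C | starting material
3 | 7-[(2-methylbut-3-en-2-yl)oxy]-4H-chromen-4-one | C=CC(C)(C)Oc1ccc2c(=O)ccoc2c1 | intermediate
4 | 8-(3-methylbut-2-en-1-yl)-8H-chromene-4,7-dione, racemic ortho-dienone (not isolated) | CC(C)=CCC1C(=O)C=CC2=C1OC=CC2=O | intermediate
5 | 7-hydroxy-8-(3-methylbut-2-en-1-yl)-4H-chromen-4-one | CC(C)=CCc1c(O)ccc2c(=O)ccoc12 | intermediate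
6 | 4-bromophenol | Oc1ccc(Br)cc1 | starting material
7 | 1-bromo-3-methylbut-2-ene (prenyl bromide) | CC(C)=CCBr | starting material
8 | 4-bromo-2-(3-methylbut-2-en-1-yl)phenol | CC(C)=CCc1cc(Br)ccc1O | intermediate
9 | 3-methylbut-2-enal (prenal) | CC(C)=CC=O | starting material
10 | 6-bromo-4-(2-methylprop-1-en-1-yl)-8-(3-methylbut-2-en-1-yl)-2-phenyl-4H-1,3,2-benzodioxaborinine, racemic (not isolated) | CC(C)=CCc1cc(Br)cc2c1OB(c1ccccc1)OC2C=C(C)C | intermediate
11 | 4-bromo-6-(3-methylbut-2-en-1-ylidene)-2-(3-methylbut-2-en-1-yl)cyclohexa-2,4-dien-1-one, ortho-quinone methide (not isolated) | CC(C)=CCC1=CC(Br)=CC(=CC=C(C)C)C1=O | intermediate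
12 | 6-bromo-2,2-dimethyl-8-(3-methylbut-2-en-1-yl)-2H-chromene | CC(C)=CCc1cc(Br)cc2c1OC(C)(C)C=C2 | intermediate
13 | 8-(3-methylbut-2-en-1-yl)-7-(triethylsilyloxy)-4H-chromen-4-one (not isolated) | CC(C)=CCc1c(O[Si](CC)(CC)CC)ccc2c(=O)ccoc12 | intermediate
14 | (t-BuPyOx)NiCl[η3-8-(3-methylbut-2-en-1-yl)-4,7-bis(triethylsilyloxy)chromen-2-yl], drawn as the (2R) σ-form with the ligand left out of the SMILES (not isolated) | Cl[Ni][C@@H]1C=C(O[Si](CC)(CC)CC)c2ccc(O[Si](CC)(CC)CC)c(CC=C(C)C)c2O1 | intermediate
15 | (2S)-2-[2,2-dimethyl-8-(3-methylbut-2-en-1-yl)-2H-chromen-6-yl]-8-(3-methylbut-2-en-1-yl)-4,7-bis(triethylsilyloxy)-2H-chromene (not isolated) | CC(C)=CCc1cc([C@@H]2C=C(O[Si](CC)(CC)CC)c3ccc(O[Si](CC)(CC)CC)c(CC=C(C)C)c3O2)cc2c1OC(C)(C)C=C2 | intermediate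
16 | (2S)-2-[2,2-dimethyl-8-(3-methylbut-2-en-1-yl)-2H-chromen-6-yl]-7-hydroxy-8-(3-methylbut-2-en-1-yl)-2,3-dihydro-4H-chromen-4-one | CC(C)=CCc1cc([C@@H]2CC(=O)c3ccc(O)c(CC=C(C)C)c3O2)cc2c1OC(C)(C)C=C2 | target

**Total step count:** 5.
**Longest linear sequence:** 3 steps (1 → 3 → 5 → 16, or 6 → 8 → 12 → 16).

**Three steps most likely to fail**

**Step 5.** Three things can go wrong:
- The donor-substituted chromone may form the allylnickel too slowly, so that 12 homocouples or is reduced.
- The enantioselectivity on a chromone is unproven.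
- Zerovalent nickel could re-ionise the allylic C2–O1 bond of 15 and erode the ee.

The fallback sets out from 12 and 5 and comes back at 16. It inverts the polarity of ring B instead of that of the chromone. Bromine–lithium exchange on 12 (n-BuLi, THF, −78 °C), then B(OiPr)3 and a mild acid work-up, gives [2,2-dimethyl-8-(3-methylbut-2-en-1-yl)-2H-chromen-6-yl]boronic acid F1. F1 is added to the free phenol 5 with Pd(OCOCF3)2 (5 mol%), t-BuPyOx (6 mol%), NH4PF6, water and ClCH2CH2Cl at 60 °C. This is a base-free enantioselective conjugate addition of an aryl–divalent palladium species to the chromone, and it gives 16 directly.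

**Step 4.** Phenol 8 is deactivated by bromine and hindered by the prenyl group, so the boron-templated hydroxyalkylation may stall. The fallback sets out from 8 and comes back at 12. O-alkylation with 3-chloro-3-methylbut-1-yne (CuCl2·2H2O cat., DBU, MeCN, 0 °C) gives 4-bromo-1-[(2-methylbut-3-yn-2-yl)oxy]-2-(3-methylbut-2-en-1-yl)benzene F2. Heating F2 in PhNEt2 at 180 °C triggers a propargyl Claisen rearrangement to the free ortho position, a 1,5-hydrogen shift and an oxa-6π electrocyclisation, which delivers 12.

**Step 2.** The tertiary allyl ether of an acidic phenol can lose isoprene on heating, and some C6 isomer may form. The fallback sets out from 1 and comes back at 5, bypassing 3. Electrophilic iodination (NIS, cat. CF3CO2H, MeCN, 0 °C) at the activated C8 gives 7-hydroxy-8-iodo-4H-chromen-4-one F3. Stille coupling of F3 with tributyl(3-methylbut-2-en-1-yl)stannane (Pd(PPh3)4, LiCl, DMF, 90 °C) then places the linear prenyl group and gives 5.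

**Further compounds**
F1 | step 5 | [2,2-dimethyl-8-(3-methylbut-2-en-1-yl)-2H-chromen-6-yl]boronic acid | CC(C)=CCc1cc(B(O)O)cc2c1OC(C)(C)C=C2
F2 | step 4 | 4-bromo-1-[(2-methylbut-3-yn-2-yl)oxy]-2-(3-methylbut-2-en-1-yl)benzene | C#CC(C)(C)Oc1ccc(Br)cc1CC=C(C)C
F3 | step 2 | 7-hydroxy-8-iodo-4H-chromen-4-one | O=c1ccoc2c(I)c(O)ccc12
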